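**Plan**

- Retrosynthesis: first the O–Si bond of a silyl-protected target is cut, then a carbonyl transposition is reversed to a 3-ethoxy enone (vinylogous ester). Next the ring bonds C2–C3 (the enone C=C) and C1–C6 (the C(=O)–CH2 bond) of the target are cut in one operation, giving a 3-siloxy-3-nonadecylcyclobutanone and ethoxyacetylene. Last, the chain–ring bond is cut (Grignard).
- Enabling feature: C5 of the target is a quaternary carbinol carbon flanked by two ring CH2 groups (C4 and C6). Atoms C3–C4–C5–C6 therefore map onto the four-membered ring of a mirror-symmetric 3,3-disubstituted cyclobutanone (its carbonyl carbon becomes C3). Ring strain drives C–C cleavage, and the two ring C(O)–CH2 bonds are enantiotopic.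
- Forward order: the C19 chain is joined first to 3-(benzyloxy)cyclobutanone; silylation, debenzylation and oxidation unveil the four-membered ketone; the six-membered ring arises by nickel-catalysed two-carbon ring expansion with the alkyne. The bond made to the former carbonyl carbon becomes the C2=C3 double bond after hydride reduction and acid hydrolysis; desilylation ends the route.
- Stereochemistry: the only stereocenter is created in the ring expansion, where a chiral ligand selects one of the two enantiotopic ring bonds. No later step breaks a bond at this carbon.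

Key step: step 5

Assumption: the sense of induction of the chiral nickel catalyst cannot be predicted reliably; the ligand antipode in step 5 is the one that gives the (R)-configured vinylogous ester.

Remark: the descriptor changes from R in the vinylogous ester to S after the transposition only because the CIP ranking of the two ring arms is exchanged; the spatial arrangement stays the same.

**Route**

Step 1
Reactants: 1 1-bromononadecane; 2 3-(benzyloxy)cyclobutan-1-one
Product: 4 3-(benzyloxy)-1-nonadecylcyclobutan-1-ol, via nonadecylmagnesium bromide 3 (not isolated)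
Conditions: Mg, THF, reflux; then 2, THF, 0 °C → rt; aqueous work-up
Reagents that add atoms: none
Why: Formation of the primary Grignard reagent and its 1,2-addition to the strained cyclobutanone carbonyl (Grignard addition) should be fast because rehybridization relieves ring strain, and although both cis and trans adducts (each achiral) may form, this isomerism is erased in step 4.

Step 2
Reactants: 4 3-(benzyloxy)-1-nonadecylcyclobutan-1-ol
Product: 5 {[3-(benzyloxy)-1-nonadecylcyclobutyl]oxy}triethylsilane
Conditions: Et3SiOTf, 2,6-lutidine, CH2Cl2, −78 → 0 °C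
Reagents that add atoms: triethylsilyl trifluoromethanesulfonate, CC[Si](CC)(CC)OS(=O)(=O)C(F)(F)F
Why: Silyl ether formation with the reactive silyl triflate and 2,6-lutidine (O-silylation) should protect the hindered tertiary alcohol, which guards against retro-aldol ring opening once the β-ketone is unveiled and against alkoxide chemistry at nickel in step 5.

Step 3
Reactants: 5 {[3-(benzyloxy)-1-nonadecylcyclobutyl]oxy}triethylsilane
Product: 6 3-nonadecyl-3-[(triethylsilyl)oxy]cyclobutan-1-ol
Conditions: H2 (1 atm), Pd/C, EtOAc, rt
Reagents that add atoms: none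
Why: Catalytic hydrogenolysis of the benzyl ether over palladium in a non-protic solvent should free the secondary alcohol while the triethylsilyl ether and the cyclobutane ring stay intact.

Step 4
Reactants: 6 3-nonadecyl-3-[(triethylsilyl)oxy]cyclobutan-1-ol
Product: 7 3-nonadecyl-3-[(triethylsilyl)oxy]cyclobutan-1-one
Conditions: Dess–Martin periodinane, NaHCO3, CH2Cl2, 0 °C → rt
Reagents that add atoms: none
Why: Dess–Martin oxidation of the secondary cyclobutanol under buffered conditions should give the β-siloxy cyclobutanone without β-elimination and merges the cis/trans isomers into one achiral ketone with a mirror plane through C1 and C3.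

Step 5
Reactants: 7 3-nonadecyl-3-[(triethylsilyl)oxy]cyclobutan-1-one; 8 ethoxyethyne (ethoxyacetylene)
Product: 9 (R)-3-ethoxy-5-nonadecyl-5-[(triethylsilyl)oxy]cyclohex-2-en-1-one
Conditions: Ni(cod)2 (10 mol %), BINOL-derived N,N-bis(1-phenylethyl)phosphoramidite (20 mol %; diastereomer with both phenylethyl centers unlike the axis, as the antipode that gives 9), toluene, 60 °C, slow addition of 8 (2 equiv)
Reagents that add atoms: none
Why: Proposed new method: zerovalent nickel should couple the carbonyl of 7 with the ynol ether by oxidative cyclization (C–C bond between the carbonyl carbon and the electron-rich unsubstituted alkyne carbon, nickel on the ethoxy-bearing carbon) to a spiro oxanickelacyclopentene, after which strain-driven β-carbon elimination of one ring C(O)–CH2 bond gives a seven-membered nickelacycle and C(sp3)–C(sp2) reductive elimination joins the freed CH2 to the ethoxy-bearing carbon. The closest known reaction type is the nickel-catalysed intermolecular [4+2] insertion of internal alkynes into cyclobutanones, together with enantioselective nickel-catalysed intramolecular alkene insertions into 3-substituted cyclobutanones; new here are the ynol ether partner and the intermolecular selection between enantiotopic bonds. The six-membered ring is closed by that reductive elimination, that is, by a two-carbon ring expansion (formal [4+2] annulation) of the four-membered ring and not by a Baldwin-type cyclization. The quaternary carbon, prochiral in 7, becomes the stereocenter when the chiral phosphoramidite on nickel decides which of the two enantiotopic C(O)–CH2 bonds is cleaved (catalyst control). The step needs regioselectivity, which the polarization of the ynol ether and its small hydrogen terminus should secure, enantiotopic-bond selectivity, for which the sterically very different siloxy and alkyl substituents at C3 give the ligand a handle, and chemoselectivity over alkyne oligomerization, which slow addition of 8 addresses.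

Step 6
Reactants: 9 (R)-3-ethoxy-5-nonadecyl-5-[(triethylsilyl)oxy]cyclohex-2-en-1-one
Product: 11 (S)-5-nonadecyl-5-[(triethylsilyl)oxy]cyclohex-2-en-1-one, via allylic alcohol 10 (not isolated)
Conditions: i-Bu2AlH, CH2Cl2, −78 °C; then 5 % aq. oxalic acid, THF, 0 °C
Reagents that add atoms: water, O
Why: Stork–Danheiser enone transposition: 1,2-reduction of the vinylogous ester carbonyl by the aluminium hydride and mild acid hydrolysis of the resulting 3-ethoxy allylic alcohol (ionization to the ethoxy-stabilized allyl cation, addition of water at the ethoxy-bearing carbon, loss of ethanol) should place the carbonyl on the former ethoxy carbon and the double bond on the former carbonyl carbon, with the quaternary stereocenter untouched.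

Step 7
Reactants: 11 (S)-5-nonadecyl-5-[(triethylsilyl)oxy]cyclohex-2-en-1-one
Product: 12 (S)-5-hydroxy-5-nonadecylcyclohex-2-en-1-one
Conditions: HF·pyridine, pyridine, THF, 0 °C → rt
Reagents that add atoms: none
Why: Cleavage of the tertiary triethylsilyl ether by buffered HF·pyridine (fluoride-mediated desilylation) should free the alcohol under conditions mild enough to avoid dehydration of the β-hydroxy ketone, and no bond at the stereocenter is broken.

**Compound list**

1 | 1-bromononadecane | CCCCCCCCCCCCCCCCCCCBr | starting material
2 | 3-(benzyloxy)cyclobutan-1-one | O=C1CC(OCc2ccccc2)C1 | starting material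
3 | nonadecylmagnesium bromide (formed in the flask) | CCCCCCCCCCCCCCCCCCC[Mg]Br | intermediate
4 | 3-(benzyloxy)-1-nonadecylcyclobutan-1-ol (cis/trans mixture, both isomers achiral) | OC1(CCCCCCCCCCCCCCCCCCC)CC(OCc2ccccc2)C1 | intermediate
5 | {[3-(benzyloxy)-1-nonadecylcyclobutyl]oxy}triethylsilane (cis/trans mixture, both isomers achiral) | CC[Si](CC)(CC)OC1(CCCCCCCCCCCCCCCCCCC)CC(OCc2ccccc2)C1 | intermediate
6 | 3-nonadecyl-3-[(triethylsilyl)oxy]cyclobutan-1-ol (cis/trans mixture, both isomers achiral) | CC[Si](CC)(CC)OC1(CCCCCCCCCCCCCCCCCCC)CC(O)C1 | intermediate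
7 | 3-nonadecyl-3-[(triethylsilyl)oxy]cyclobutan-1-one (achiral, prochiral at C3) | CC[Si](CC)(CC)OC1(CCCCCCCCCCCCCCCCCCC)CC(=O)C1 | intermediate
8 | ethoxyethyne (ethoxyacetylene) | C#COCC | starting material
9 | (R)-3-ethoxy-5-nonadecyl-5-[(triethylsilyl)oxy]cyclohex-2-en-1-one | CCCCCCCCCCCCCCCCCCC[C@]1(O[Si](CC)(CC)CC)CC(=O)C=C(OCC)C1 | intermediate
10 | (1RS,5S)-3-ethoxy-5-nonadecyl-5-[(triethylsilyl)oxy]cyclohex-2-en-1-ol (epimers at C1, formed in the flask) | CCCCCCCCCCCCCCCCCCC[C@]1(O[Si](CC)(CC)CC)CC(O)C=C(OCC)C1 | intermediate
11 | (S)-5-nonadecyl-5-[(triethylsilyl)oxy]cyclohex-2-en-1-one | CCCCCCCCCCCCCCCCCCC[C@]1(O[Si](CC)(CC)CC)CC=CC(=O)C1 | intermediate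
12 | (S)-5-hydroxy-5-nonadecylcyclohex-2-en-1-one | CCCCCCCCCCCCCCCCCCC[C@]1(O)CC=CC(=O)C1 | target

**Summary**

Total step count: 7
Longest linear sequence: 7 steps (from 1 or 2 to 12)

**Steps most likely to fail**

1. Step 5 (proposed new method). The ynol ether may oligomerize at nickel, insertion may occur with the opposite regiochemistry, the alkylnickel intermediate may undergo β-siloxy elimination, or the ligand may discriminate the enantiotopic ring bonds poorly. The fallback uses known chemistry only, sets out from 3 and comes back at 12. Nonadecylmagnesium bromide 3 is added across propargyl alcohol (pre-deprotonated with i-PrMgCl) under CuI catalysis (carbomagnesiation) to give 2-nonadecylprop-2-en-1-ol F1. Sharpless asymmetric epoxidation [Ti(OiPr)4, D-(−)-diethyl tartrate, t-BuOOH, 4 Å molecular sieves, CH2Cl2, −20 °C] should give (R)-(2-nonadecyloxiran-2-yl)methanol F2. Immediate tosylation (TsCl, Et3N, DMAP) gives (S)-(2-nonadecyloxiran-2-yl)methyl 4-methylbenzenesulfonate F3; this blocks the Payne rearrangement. Vinylmagnesium bromide with catalytic CuI opens the oxirane at its CH2 to (S)-2-hydroxy-2-nonadecylpent-4-en-1-yl 4-methylbenzenesulfonate F4, which K2CO3 in MeOH closes to (S)-2-nonadecyl-2-(prop-2-en-1-yl)oxirane F5. 1-Lithio-1-methoxyallene (from methoxyallene and n-BuLi, THF) opens F5 at its CH2 to (S)-3-methoxy-5-nonadecylocta-1,2,7-trien-5-ol F6, and mild aqueous acid hydrolyses the allenyl ether to (S)-5-hydroxy-5-nonadecylocta-1,7-dien-3-one F7. Ring-closing metathesis with the second-generation Grubbs catalyst RuCl2(=CHPh)(H2IMes)(PCy3) in CH2Cl2 then closes the C2=C3 bond and should give 12 directly.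

2. Step 7. Desilylation may trigger elimination of the tertiary oxygen function β to the ketone, followed by tautomerization to a phenol (aromatization), or the hindered tertiary silyl ether may cleave incompletely. The fallback sets out from 9 and comes back at 12: the silyl group is removed one stage earlier, where the vinylogous ester carbonyl activates the ring far less. HF·pyridine converts 9 to (R)-3-ethoxy-5-hydroxy-5-nonadecylcyclohex-2-en-1-one F8. Excess i-Bu2AlH (the tertiary aluminium alkoxide formed in situ is inert) reduces F8 to (1RS,5S)-3-ethoxy-5-nonadecylcyclohex-2-ene-1,5-diol F9, and dilute oxalic acid effects the Stork–Danheiser transposition to 12, so the free target meets only this mild acid.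

3. Step 1. Wurtz-type homocoupling may compete during formation of the long-chain Grignard reagent, and enolization or self-condensation of the strained ketone may compete with addition. The fallback sets out from 2 and comes back at 6: the chain is introduced as a far less basic acetylide and saturated in the same hydrogenation that removes the benzyl group. 1-Nonadecyne is deprotonated with n-BuLi (THF, −78 °C) and added to 2 to give 3-(benzyloxy)-1-(nonadec-1-yn-1-yl)cyclobutan-1-ol F10. Et3SiOTf/2,6-lutidine gives {[3-(benzyloxy)-1-(nonadec-1-yn-1-yl)cyclobutyl]oxy}triethylsilane F11. Hydrogenation (H2, Pd/C, EtOAc) reduces the alkyne to the alkyl chain and cleaves the benzyl ether, giving 6.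

Further compounds
F1 | step 5 | 2-nonadecylprop-2-en-1-ol | C=C(CO)CCCCCCCCCCCCCCCCCCC
F2 | step 5 | (R)-(2-nonadecyloxiran-2-yl)methanol | CCCCCCCCCCCCCCCCCCC[C@]1(CO)OC1
F3 | step 5 | (S)-(2-nonadecyloxiran-2-yl)methyl 4-methylbenzenesulfonate | CCCCCCCCCCCCCCCCCCC[C@]1(COS(=O)(=O)c2ccc(C)cc2)OC1
F4 | step 5 | (S)-2-hydroxy-2-nonadecylpent-4-en-1-yl 4-methylbenzenesulfonate | CCCCCCCCCCCCCCCCCCC[C@](CC=C)(COS(=O)(=O)c1ccc(C)cc1)O
F5 | step 5 | (S)-2-nonadecyl-2-(prop-2-en-1-yl)oxirane | CCCCCCCCCCCCCCCCCCC[C@]1(CC=C)CO1
F6 | step 5 | (S)-3-methoxy-5-nonadecylocta-1,2,7-trien-5-ol | CCCCCCCCCCCCCCCCCCC[C@](CC(OC)=C=C)(O)CC=C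
F7 | step 5 | (S)-5-hydroxy-5-nonadecylocta-1,7-dien-3-one | CCCCCCCCCCCCCCCCCCC[C@](CC(=O)C=C)(O)CC=C
F8 | step 7 | (R)-3-ethoxy-5-hydroxy-5-nonadecylcyclohex-2-en-1-one | CCCCCCCCCCCCCCCCCCC[C@]1(O)CC(=O)C=C(OCC)C1
F9 | step 7 | (1RS,5S)-3-ethoxy-5-nonadecylcyclohex-2-ene-1,5-diol | CCCCCCCCCCCCCCCCCCC[C@]1(O)CC(O)C=C(OCC)C1
F10 | step 1 | 3-(benzyloxy)-1-(nonadec-1-yn-1-yl)cyclobutan-1-ol | OC1(C#CCCCCCCCCCCCCCCCCC)CC(OCc2ccccc2)C1
F11 | step 1 | {[3-(benzyloxy)-1-(nonadec-1-yn-1-yl)cyclobutyl]oxy}triethylsilane | CC[Si](CC)(CC)OC1(C#CCCCCCCCCCCCCCCCCC)CC(OCc2ccccc2)C1
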